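## Retrosynthetic overview

- Last step: both allylic C–O bonds are made in one operation, by palladium-catalysed oxidative 1,4-diacetoxylation of the 2-alkyl-1,3-diene of a C20 triene hydrocarbon. This step also fixes the E trisubstituted alkene that carries the two acetoxymethyl groups.
- The triene is a C10 + C10 union at the CH2–CH2 bond next to the ring: the α-sulfonyl carbanion of (S)-α-cyclogeranyl phenyl sulfone is alkylated with (E)-8-bromomyrcene, then the sulfone is removed reductively.
- (E)-8-Bromomyrcene comes from myrcene by allylic oxidation and bromination.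
- The only ring (the cyclohexene) is formed first, together with the single stereocentre, by a new catalytic enantioselective proton-initiated cyclisation of geranyl phenyl sulfone (from geranyl bromide).

Assumption: the step 2 catalyst, written (S,S)-IDPi, is the imidodiphosphorimidate Brønsted acid built from two (S)-3,3'-bis[3,5-bis(trifluoromethyl)phenyl]-BINOL phosphorus units joined P–N–P, each phosphorus carrying an N-triflyl imino group; the (S,S) antipode is taken as the one that gives the (S) product, and if the sense proves opposite the (R,R) antipode is used with nothing else changed.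

## Route

Step 1
Reactants: 1 geranyl bromide
Product: 2 geranyl phenyl sulfone
Conditions: PhSO2Na (1.3 equiv), DMF, 25 °C
Reagents that add atoms: sodium benzenesulfinate, [Na+].[O-]S(=O)c1ccccc1
Why: SN2 S-alkylation of the sulfinate by the primary allylic bromide (sulfinate alkylation) gives the allylic sulfone and leaves the E alkene untouched.

Step 2
Reactants: 2 geranyl phenyl sulfone
Product: 3 (S)-α-cyclogeranyl phenyl sulfone
Conditions: (S,S)-IDPi (5 mol%), (CF3)3COH/CH2Cl2 (1:1), −20 °C, 48 h
Reagents that add atoms: none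
Why: Proposed new method: the confined chiral acid protonates the electron-richer 6,7-alkene (the 2,3-alkene is deactivated by the allylic sulfonyl group) to a tertiary cation held as a contact ion pair, the 2,3-alkene closes the six-membered ring through one of the two enantiomeric chair folds selected by the catalyst pocket and by hydrogen bonding to the sulfonyl oxygens, and the catalyst anion then removes a ring CH2 proton (E1, endocyclic alkene as in the pseudoionone to α-ionone cyclisation), so the ring, the α-alkene and the (S) stereocentre are set at once; the closest known reactions are the racemic H2SO4/AcOH cyclisation of geranyl sulfones and chiral-Brønsted-acid-catalysed enantioselective polyene cyclisations such as homofarnesol to ambrox.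

Step 3
Reactants: 4 myrcene
Product: 5 (2E)-2-methyl-6-methylideneocta-2,7-dien-1-ol
Conditions: SeO2 (0.3 equiv), t-BuOOH (2 equiv), salicylic acid (10 mol%), CH2Cl2, 0 to 25 °C
Reagents that add atoms: tert-butyl hydroperoxide, CC(C)(C)OO (net oxygen source); selenium dioxide, O=[Se]=O (transfers the oxygen, recycled)
Why: SeO2/t-BuOOH allylic oxidation (ene reaction, then [2,3]-sigmatropic shift) attacks the most electron-rich trisubstituted alkene at its E methyl group and gives the E primary allylic alcohol without touching the conjugated diene.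

Step 4
Reactants: 5 (2E)-2-methyl-6-methylideneocta-2,7-dien-1-ol
Product: 6 (6E)-8-bromo-7-methyl-3-methylideneocta-1,6-diene
Conditions: CBr4 (1.2 equiv), PPh3 (1.25 equiv), CH2Cl2, −20 to 0 °C
Reagents that add atoms: tetrabromomethane, BrC(Br)(Br)Br
Why: Appel bromination converts the primary allylic alcohol to the bromide under neutral conditions, without allylic transposition or loss of the E geometry.

Step 5
Reactants: 3 (S)-α-cyclogeranyl phenyl sulfone; 6 (6E)-8-bromo-7-methyl-3-methylideneocta-1,6-diene
Product: 8 coupled sulfone ({(3E)-3-methyl-7-methylidene-1-[(1S)-2,6,6-trimethylcyclohex-2-en-1-yl]nona-3,8-dien-1-yl}sulfonyl)benzene, via α-lithio sulfone 7 (not isolated)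
Conditions: n-BuLi (1.05 equiv), THF, −78 °C; then 6, −78 to −20 °C
Reagents that add atoms: none
Why: Julia-type sulfone alkylation, in which the α-sulfonyl carbanion displaces the primary allylic bromide by SN2 to form the CH2–CH2 bond next to the ring; the ring stereocentre is β to sulfur and is not deprotonated, and the new sulfone-bearing carbon (both epimers) is erased in step 6.

Step 6
Reactants: 8 coupled sulfone
Product: 9 (6S)-1,5,5-trimethyl-6-[(3E)-3-methyl-7-methylidenenona-3,8-dien-1-yl]cyclohex-1-ene
Conditions: 6% Na(Hg) (4 equiv Na), Na2HPO4 (4 equiv), MeOH/THF (3:1), −20 °C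
Reagents that add atoms: none
Why: Reductive desulfonylation by electron transfer from sodium amalgam cleaves the C–S bond of the alkyl phenyl sulfone under buffered conditions that leave the isolated alkenes, the unactivated diene and the stereocentre untouched.

Step 7
Reactants: 9 (6S)-1,5,5-trimethyl-6-[(3E)-3-methyl-7-methylidenenona-3,8-dien-1-yl]cyclohex-1-ene
Product: 10 (2E)-2-{(3E)-4-methyl-6-[(1S)-2,6,6-trimethylcyclohex-2-en-1-yl]hex-3-en-1-yl}but-2-ene-1,4-diyl diacetate
Conditions: Pd(OAc)2 (5 mol%), p-benzoquinone (20 mol%), MnO2 (1.3 equiv), LiOAc (3 equiv), AcOH, 25 °C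
Reagents that add atoms: acetic acid, CC(=O)O (both acetoxy groups); lithium acetate, [Li+].CC(=O)[O-] (acetate carrier, regenerated from acetic acid)
Why: Bäckvall-type chloride-free oxidative 1,4-diacetoxylation, in which divalent palladium engages only the conjugated diene, acetoxypalladation gives a π-allylpalladium intermediate that acetate attacks at its unsubstituted terminus, and benzoquinone (recycled by MnO2) reoxidises zerovalent palladium; as with isoprene the 1,4-adduct is expected with the two acetoxymethyl groups trans (E), and no stereocentre is formed or touched.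

## Compound list

1 | geranyl bromide, (2E)-1-bromo-3,7-dimethylocta-2,6-diene | CC(C)=CCC/C(C)=C/CBr | starting material
2 | geranyl phenyl sulfone, {[(2E)-3,7-dimethylocta-2,6-dien-1-yl]sulfonyl}benzene | CC(C)=CCC/C(C)=C/CS(=O)(=O)c1ccccc1 | intermediate
3 | (S)-α-cyclogeranyl phenyl sulfone, ({[(1S)-2,6,6-trimethylcyclohex-2-en-1-yl]methyl}sulfonyl)benzene | O=S(=O)(c1ccccc1)C[C@@H]1C(C)=CCCC1(C)C | intermediate
4 | myrcene, 7-methyl-3-methylideneocta-1,6-diene | C=CC(=C)CCC=C(C)C | starting material
5 | (E)-8-hydroxymyrcene, (2E)-2-methyl-6-methylideneocta-2,7-dien-1-ol | C=CC(=C)CC/C=C(\C)CO | intermediate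
6 | (E)-8-bromomyrcene, (6E)-8-bromo-7-methyl-3-methylideneocta-1,6-diene | C=CC(=C)CC/C=C(\C)CBr | intermediate
7 | α-lithio sulfone, 3 lithiated at the CH2 between sulfur and the ring | [Li]C([C@@H]1C(C)=CCCC1(C)C)S(=O)(=O)c1ccccc1 | intermediate (not isolated)
8 | coupled sulfone, ({(3E)-3-methyl-7-methylidene-1-[(1S)-2,6,6-trimethylcyclohex-2-en-1-yl]nona-3,8-dien-1-yl}sulfonyl)benzene, both epimers at the sulfone carbon | C=CC(=C)CC/C=C(\C)CC([C@@H]1C(C)=CCCC1(C)C)S(=O)(=O)c1ccccc1 | intermediate
9 | triene, (6S)-1,5,5-trimethyl-6-[(3E)-3-methyl-7-methylidenenona-3,8-dien-1-yl]cyclohex-1-ene | C=CC(=C)CC/C=C(\C)CC[C@@H]1C(C)=CCCC1(C)C | intermediate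
10 | (2E)-2-{(3E)-4-methyl-6-[(1S)-2,6,6-trimethylcyclohex-2-en-1-yl]hex-3-en-1-yl}but-2-ene-1,4-diyl diacetate | CC(=O)OC/C=C(\CC/C=C(\C)CC[C@@H]1C(C)=CCCC1(C)C)COC(C)=O | target

## Step count and risks

Total step count: 7. Longest linear sequence: 5 steps (steps 1, 2, 5, 6, 7).

The three steps most likely to fail:

**Step 2 (the proposed new method).** Risks are slow cyclisation of the sulfone-deactivated diene, formation of the exocyclic or tetrasubstituted alkene isomers, and modest enantioselectivity. The fallback sets out from 2 and comes back at 3. Compound 2 is cyclised with H2SO4/AcOH at 0 °C (known racemic cation–olefin cyclisation) to racemic α-cyclogeranyl phenyl sulfone F1. This is resolved by preparative supercritical-fluid chromatography on an amylose tris(3,5-dimethylphenylcarbamate) phase, which gives 3 and its mirror image (R)-α-cyclogeranyl phenyl sulfone F2, which is discarded.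

**Step 7.** Risks are an insufficient E/Z ratio (the alkyl chain and the acetoxymethyl group compete for the same position on the π-allyl), 1,2-adducts, capture of the π-allylpalladium by the tethered trisubstituted alkene, and Diels–Alder addition of the diene to benzoquinone. The fallback sets out from 3 (through its lithio derivative 7) and comes back at 10; it fixes the alkene geometry by a known anti-carbometalation instead.
- 5-Bromo-2-methylpent-2-ene and Mg in THF give (4-methylpent-3-en-1-yl)magnesium bromide F6.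
- F6 is added to 2-butyne-1,4-diol (pre-deprotonated with EtMgBr; CuI 10 mol%, THF, reflux; copper-catalysed anti-carbomagnesiation of a propargylic alkoxide) to give (2E)-2-(4-methylpent-3-en-1-yl)but-2-ene-1,4-diol F7.
- t-BuMe2SiCl/imidazole gives (2E)-1,4-bis[(tert-butyldimethylsilyl)oxy]-2-(4-methylpent-3-en-1-yl)but-2-ene F8.
- SeO2/t-BuOOH gives (2E,6E)-8-[(tert-butyldimethylsilyl)oxy]-6-{[(tert-butyldimethylsilyl)oxy]methyl}-2-methylocta-2,6-dien-1-ol F9.
- CBr4/PPh3 gives (2E,6E)-8-bromo-1-[(tert-butyldimethylsilyl)oxy]-3-{[(tert-butyldimethylsilyl)oxy]methyl}-7-methylocta-2,6-diene F10.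
- Alkylation of 7 with F10 (THF, −78 °C) gives the silyl-protected C20 sulfone F11.
- Na(Hg)/Na2HPO4 in MeOH/THF gives the desulfonylated bis-silyl ether F12.
- Bu4NF in THF gives (2E)-2-{(3E)-4-methyl-6-[(1S)-2,6,6-trimethylcyclohex-2-en-1-yl]hex-3-en-1-yl}but-2-ene-1,4-diol F13.
- Ac2O/pyridine gives 10.

**Step 3.** Risks are moderate yield, over-oxidation to the enal and some attack at the diene. The fallback sets out from 4 and comes back at 5; it builds the E trisubstituted alkene by olefination instead of C–H oxidation. mCPBA (CH2Cl2, 0 °C) epoxidises the trisubstituted alkene of 4 to 2,2-dimethyl-3-(3-methylidenepent-4-en-1-yl)oxirane F3. H5IO6 (THF/H2O, 0 °C) cleaves it to 4-methylidenehex-5-enal F4. Wittig olefination with Ph3P=C(CH3)CO2Et (CH2Cl2, 25 °C) gives ethyl (2E)-2-methyl-6-methylideneocta-2,7-dienoate F5. i-Bu2AlH (CH2Cl2, −78 °C) reduces it to 5.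

## Further compounds

F1 | step 2 | racemic α-cyclogeranyl phenyl sulfone, ({[2,6,6-trimethylcyclohex-2-en-1-yl]methyl}sulfonyl)benzene | CC1=CCCC(C)(C)C1CS(=O)(=O)c1ccccc1
F2 | step 2 | (R)-α-cyclogeranyl phenyl sulfone | O=S(=O)(c1ccccc1)C[C@H]1C(C)=CCCC1(C)C
F3 | step 3 | 2,2-dimethyl-3-(3-methylidenepent-4-en-1-yl)oxirane (myrcene 6,7-epoxide, racemic) | CC1(C)OC1CCC(=C)C=C
F4 | step 3 | 4-methylidenehex-5-enal | O=CCCC(=C)C=C
F5 | step 3 | ethyl (2E)-2-methyl-6-methylideneocta-2,7-dienoate | CCOC(=O)/C(C)=C/CCC(=C)C=C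
F6 | step 7 | (4-methylpent-3-en-1-yl)magnesium bromide | CC(C)=CCC[Mg]Br
F7 | step 7 | (2E)-2-(4-methylpent-3-en-1-yl)but-2-ene-1,4-diol | CC(C)=CCC/C(CO)=C\CO
F8 | step 7 | (2E)-1,4-bis[(tert-butyldimethylsilyl)oxy]-2-(4-methylpent-3-en-1-yl)but-2-ene | CC(C)=CCC/C(CO[Si](C)(C)C(C)(C)C)=C\CO[Si](C)(C)C(C)(C)C
F9 | step 7 | (2E,6E)-8-[(tert-butyldimethylsilyl)oxy]-6-{[(tert-butyldimethylsilyl)oxy]methyl}-2-methylocta-2,6-dien-1-ol | OC/C(C)=C/CC/C(CO[Si](C)(C)C(C)(C)C)=C\CO[Si](C)(C)C(C)(C)C
F10 | step 7 | (2E,6E)-8-bromo-1-[(tert-butyldimethylsilyl)oxy]-3-{[(tert-butyldimethylsilyl)oxy]methyl}-7-methylocta-2,6-diene | BrC/C(C)=C/CC/C(CO[Si](C)(C)C(C)(C)C)=C\CO[Si](C)(C)C(C)(C)C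
F11 | step 7 | bis(tert-butyldimethylsilyl) ether of diol F13 carrying a phenylsulfonyl group on the chain carbon attached to the ring (both epimers) | CC(C)(C)[Si](C)(C)OC/C=C(\CC/C=C(\C)CC(S(=O)(=O)c1ccccc1)[C@@H]1C(C)=CCCC1(C)C)CO[Si](C)(C)C(C)(C)C
F12 | step 7 | bis(tert-butyldimethylsilyl) ether of diol F13 | CC(C)(C)[Si](C)(C)OC/C=C(\CC/C=C(\C)CC[C@@H]1C(C)=CCCC1(C)C)CO[Si](C)(C)C(C)(C)C
F13 | step 7 | (2E)-2-{(3E)-4-methyl-6-[(1S)-2,6,6-trimethylcyclohex-2-en-1-yl]hex-3-en-1-yl}but-2-ene-1,4-diol | OC/C=C(\CC/C=C(\C)CC[C@@H]1C(C)=CCCC1(C)C)CO
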